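**Plan**

- Retrosynthesis: the angelate C–O bond at O3 is cut first, then the C3–C4 bond of ring A. The cis-3,4-diol is a pinacol retron, and because C4 sits on C5 of the C5=C6 alkene, the precursor is a 1-acetylcyclohexene (ring B) whose neighbouring quaternary C10 carries a 3-oxopropyl chain (a 1,6-keto aldehyde).
- Next the C4–C5 bond (acetyl from the enol triflate of a C5 ketone), the C12 oxidation level (acrylate from isopropenyl) and the C1–C10 bond (Michael addition to methyl acrylate) are cut, which leads to (+)-dihydrocarvone.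
- Forward: ring B is taken intact from dihydrocarvone, the C1–C3 chain is joined at C10, both side chains are adjusted, and ring A is closed last by reductive C3–C4 coupling. Angeloylation of O3 ends the route.
- Stereochemistry: C7 comes from the chiral pool, C10 from the (R)-1-phenylethylamine auxiliary, and C3 and C4 are set together in the ring closure under control of C10 and samarium chelation.

Key step: step 8

Remark: eudesmane numbering is used throughout (ring A = C1–C5 and C10, ring B = C5–C10, C11–C13 = acrylate carbons, C14 = methyl on C10, C15 = methyl on C4). Commercial (+)-dihydrocarvone is assumed to be the 5R material containing both C2 epimers, which converge in step 1.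

**Step 1**
Reactants: 1 (+)-dihydrocarvone; 2 (R)-1-phenylethylamine; 3 methyl acrylate
Product: 6 methyl 3-[(1S,4R)-1-methyl-2-oxo-4-(prop-1-en-2-yl)cyclohexyl]propanoate, via ketimine 4 (not isolated), via adduct ketimine 5 (not isolated)
Conditions: 2, TsOH·H2O (cat.), PhMe, reflux, Dean–Stark; then 3, THF, 50 °C; then 20% aq. AcOH, rt
Reagents that add atoms: methyl acrylate, C=CC(=O)OC; water, O
Why: Chiral-imine (secondary-enamine) Michael addition: the ketimine reacts through its more substituted enamine tautomer in an aza-ene-like transition state, so the quaternary carbon forms regioselectively and the acrylate is delivered to the face fixed by the (R)-1-phenylethyl group, which should set C10 as S (chain trans to the C7 isopropenyl, methyl cis) against the weak opposite bias of the ring, while the C2 epimers of 1 converge because this centre is planar in the enamine.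

**Step 2**
Reactants: 6 methyl 3-[(1S,4R)-1-methyl-2-oxo-4-(prop-1-en-2-yl)cyclohexyl]propanoate
Product: 7 methyl 3-[(1S,4R)-1-methyl-4-(prop-1-en-2-yl)-2-{[(trifluoromethyl)sulfonyl]oxy}cyclohex-2-en-1-yl]propanoate
Conditions: KN(SiMe3)2, THF, −78 °C; then PhNTf2, −78 to 0 °C; NH4Cl quench
Reagents that add atoms: N-phenylbis(trifluoromethanesulfonimide), O=S(=O)(N(c1ccccc1)S(=O)(=O)C(F)(F)F)C(F)(F)F
Why: Kinetic enolate O-triflation: the ketone can enolize only toward C6 because C10 is quaternary, so deprotonation at −78 °C and trapping with PhNTf2 should give the C5=C6 enol triflate without touching the less acidic ester.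

**Step 3**
Reactants: 7 methyl 3-[(1S,4R)-1-methyl-4-(prop-1-en-2-yl)-2-{[(trifluoromethyl)sulfonyl]oxy}cyclohex-2-en-1-yl]propanoate
Product: 8 (3R,6S)-6-(3-hydroxypropyl)-6-methyl-3-(prop-1-en-2-yl)cyclohex-1-en-1-yl trifluoromethanesulfonate
Conditions: i-Bu2AlH (2.5 equiv), CH2Cl2, −78 to −20 °C; aq. potassium sodium tartrate
Reagents that add atoms: none
Why: DIBAL-H ester reduction: excess hydride takes the methyl ester to the primary alcohol (C3 at the alcohol level, kept distinct from the later C12 ester) while the enol triflate and the alkene are inert at low temperature.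

**Step 4**
Reactants: 8 (3R,6S)-6-(3-hydroxypropyl)-6-methyl-3-(prop-1-en-2-yl)cyclohex-1-en-1-yl trifluoromethanesulfonate
Product: 10 (3R,6S)-6-(3-hydroxypropyl)-6-methyl-3-(3-oxoprop-1-en-2-yl)cyclohex-1-en-1-yl trifluoromethanesulfonate, via allylic alcohol 9 (not isolated)
Conditions: SeO2 (cat.), t-BuOOH, CH2Cl2, 0 °C to rt; filtration; then MnO2 (excess), CH2Cl2, rt
Reagents that add atoms: selenium dioxide, O=[Se]=O; tert-butyl hydroperoxide, CC(C)(C)OO
Why: SeO2 allylic oxidation (ene reaction then [2,3]-sigmatropic shift) followed by MnO2 oxidation: the electron-rich 1,1-disubstituted alkene reacts in preference to the electron-poor enol triflate, hydrogen is taken from the methyl group and not from the ring C7–H that lies in the alkene plane, and MnO2 oxidizes only the allylic alcohol, so the C7 stereocentre and the saturated primary alcohol are kept.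

**Step 5**
Reactants: 10 (3R,6S)-6-(3-hydroxypropyl)-6-methyl-3-(3-oxoprop-1-en-2-yl)cyclohex-1-en-1-yl trifluoromethanesulfonate
Product: 12 methyl 2-[(1R,4S)-4-(3-hydroxypropyl)-4-methyl-3-{[(trifluoromethyl)sulfonyl]oxy}cyclohex-2-en-1-yl]prop-2-enoate, via acrylic acid 11 (not isolated)
Conditions: NaClO2, NaH2PO4, 2-methyl-2-butene, t-BuOH/H2O, 0 °C to rt; extraction; then TMSCHN2, PhMe/MeOH, 0 °C
Reagents that add atoms: sodium chlorite, [Na+].[O-]Cl=O; trimethylsilyldiazomethane, C[Si](C)(C)C=[N+]=[N-]
Why: Pinnick oxidation then diazoalkane esterification: chlorite converts the 2-substituted acrolein into the acrylic acid without touching the alkene (hypochlorite is scavenged) or the primary alcohol, and TMSCHN2 in methanol methylates only the carboxylic acid.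

**Step 6**
Reactants: 12 methyl 2-[(1R,4S)-4-(3-hydroxypropyl)-4-methyl-3-{[(trifluoromethyl)sulfonyl]oxy}cyclohex-2-en-1-yl]prop-2-enoate; 13 tributyl(1-ethoxyvinyl)stannane
Product: 15 methyl 2-[(1R,4S)-3-acetyl-4-(3-hydroxypropyl)-4-methylcyclohex-2-en-1-yl]prop-2-enoate, via ethoxydiene 14 (not isolated)
Conditions: 13, Pd(PPh3)4 (5 mol %), LiCl (3 equiv), CuI (10 mol %), THF, 65 °C; then 1 M HCl, THF, 0 °C to rt
Reagents that add atoms: tributyl(1-ethoxyvinyl)stannane, C=C(OCC)[Sn](CCCC)(CCCC)CCCC; water, O
Why: Stille coupling then enol ether hydrolysis: oxidative addition of the enol triflate to zerovalent palladium, chloride-assisted transmetalation from tin and reductive elimination give the 2-ethoxydiene, whose mild acid hydrolysis unveils the acetyl group on C5 with the C5=C6 bond in place, and the near-neutral conditions spare the acrylate and the doubly allylic C7–H.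

**Step 7**
Reactants: 15 methyl 2-[(1R,4S)-3-acetyl-4-(3-hydroxypropyl)-4-methylcyclohex-2-en-1-yl]prop-2-enoate
Product: 16 methyl 2-[(1R,4S)-3-acetyl-4-methyl-4-(3-oxopropyl)cyclohex-2-en-1-yl]prop-2-enoate
Conditions: Dess–Martin periodinane, NaHCO3, CH2Cl2, 0 °C to rt; used at once
Reagents that add atoms: none
Why: Dess–Martin oxidation: buffered hypervalent-iodine oxidation takes the primary alcohol to the aldehyde without enolization, so the γ-hydrogen at C7 of the enone is not disturbed and the 1,6-keto aldehyde is obtained for immediate use.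

**Step 8**
Reactants: 16 methyl 2-[(1R,4S)-3-acetyl-4-methyl-4-(3-oxopropyl)cyclohex-2-en-1-yl]prop-2-enoate
Product: 17 methyl 2-[(2R,4aS,7S,8R)-7,8-dihydroxy-4a,8-dimethyl-2,3,4,4a,5,6,7,8-octahydronaphthalen-2-yl]prop-2-enoate (methyl 3β,4β-dihydroxyeudesma-5,11(13)-dien-12-oate)
Conditions: SmI2 (2.5 equiv, 0.1 M in THF), t-BuOH (2 equiv), THF (0.01 M in substrate), −78 °C; sat. NH4Cl
Reagents that add atoms: none
Why: Electron transfer from divalent samarium to the aldehyde gives a trivalent-samarium ketyl at C3 that, held to the acetyl oxygen by the oxophilic metal, adds to the ketone carbon C4; a second electron transfer and protonation by t-BuOH give the samarium diolate and then diol 17 (ketyl–carbonyl pinacol coupling). The closest known reaction type is the SmI2-mediated intramolecular ketone–aldehyde pinacol cyclization of 1,6-dicarbonyl compounds to cis-cyclohexane-1,2-diols. Ring A (C10–C1–C2–C3–C4–C5) closes in the 6-exo-trig mode onto the C4=O bond. The cis relation of O3 and O4 follows from the samarium bridge between the two oxygens, and their orientation from C10: in the chair-like transition state the C14 methyl is axial on the forming ring, so the acetyl methyl takes the equatorial site to avoid a syn-diaxial methyl/methyl contact, which puts O4 axial and O3 equatorial on the C14 face (3S,4R). The step needs coupling at C4 rather than ketyl attack on the enone β-carbon C6 or on the acrylate, and it needs both esters untouched; the five-membered samarium chelate directs bond formation to C4, attack at C6 would demand a bridged bicyclo[3.3.1]nonane, and HMPA-free SmI2 at −78 °C under high dilution leaves the ester and the acrylate unreduced and disfavours bimolecular ketyl addition.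

**Step 9**
Reactants: 17 methyl 2-[(2R,4aS,7S,8R)-7,8-dihydroxy-4a,8-dimethyl-2,3,4,4a,5,6,7,8-octahydronaphthalen-2-yl]prop-2-enoate; 18 angelic acid
Product: 19 methyl 2-[(2R,4aS,7S,8R)-8-hydroxy-4a,8-dimethyl-7-{[(2Z)-2-methylbut-2-enoyl]oxy}-2,3,4,4a,5,6,7,8-octahydronaphthalen-2-yl]prop-2-enoate (target)
Conditions: 18, 2,4,6-trichlorobenzoyl chloride, Et3N, PhMe, rt; then 17, 75 °C
Reagents that add atoms: angelic acid, C/C=C(/C)C(=O)O
Why: Yamaguchi esterification: the preformed mixed anhydride of angelic acid acylates the equatorial secondary C3 hydroxyl while the tertiary C4 hydroxyl is too hindered to react, and the absence of a nucleophilic catalyst should keep the Z geometry of the angelate (no isomerization to the tiglate).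

**Compound list**

1 | (+)-dihydrocarvone, (2R,5R)-2-methyl-5-(prop-1-en-2-yl)cyclohexan-1-one | C=C(C)[C@H]1CC(=O)[C@H](C)CC1 | starting material
2 | (R)-1-phenylethylamine | C[C@@H](N)c1ccccc1 | starting material
3 | methyl acrylate | C=CC(=O)OC | starting material
4 | ketimine, (1R)-N-[(5R)-2-methyl-5-(prop-1-en-2-yl)cyclohexylidene]-1-phenylethanamine (both C2 epimers, in equilibrium with the enamine) | C=C(C)[C@H]1CC(=N[C@H](C)c2ccccc2)C(C)CC1 | intermediate
5 | adduct ketimine, methyl 3-[(1S,4R)-1-methyl-2-{[(1R)-1-phenylethyl]imino}-4-(prop-1-en-2-yl)cyclohexyl]propanoate | C=C(C)[C@H]1CC(=N[C@H](C)c2ccccc2)[C@](C)(CCC(=O)OC)CC1 | intermediate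
6 | methyl 3-[(1S,4R)-1-methyl-2-oxo-4-(prop-1-en-2-yl)cyclohexyl]propanoate | C=C(C)[C@H]1CC(=O)[C@](C)(CCC(=O)OC)CC1 | intermediate
7 | methyl 3-[(1S,4R)-1-methyl-4-(prop-1-en-2-yl)-2-{[(trifluoromethyl)sulfonyl]oxy}cyclohex-2-en-1-yl]propanoate | C=C(C)[C@H]1C=C(OS(=O)(=O)C(F)(F)F)[C@](C)(CCC(=O)OC)CC1 | intermediate
8 | (3R,6S)-6-(3-hydroxypropyl)-6-methyl-3-(prop-1-en-2-yl)cyclohex-1-en-1-yl trifluoromethanesulfonate | C=C(C)[C@H]1C=C(OS(=O)(=O)C(F)(F)F)[C@](C)(CCCO)CC1 | intermediate
9 | allylic alcohol, (3R,6S)-6-(3-hydroxypropyl)-3-(3-hydroxyprop-1-en-2-yl)-6-methylcyclohex-1-en-1-yl trifluoromethanesulfonate | C=C(CO)[C@H]1C=C(OS(=O)(=O)C(F)(F)F)[C@](C)(CCCO)CC1 | intermediate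
10 | (3R,6S)-6-(3-hydroxypropyl)-6-methyl-3-(3-oxoprop-1-en-2-yl)cyclohex-1-en-1-yl trifluoromethanesulfonate | C=C(C=O)[C@H]1C=C(OS(=O)(=O)C(F)(F)F)[C@](C)(CCCO)CC1 | intermediate
11 | acrylic acid, 2-[(1R,4S)-4-(3-hydroxypropyl)-4-methyl-3-{[(trifluoromethyl)sulfonyl]oxy}cyclohex-2-en-1-yl]prop-2-enoic acid | C=C(C(=O)O)[C@H]1C=C(OS(=O)(=O)C(F)(F)F)[C@](C)(CCCO)CC1 | intermediate
12 | methyl 2-[(1R,4S)-4-(3-hydroxypropyl)-4-methyl-3-{[(trifluoromethyl)sulfonyl]oxy}cyclohex-2-en-1-yl]prop-2-enoate | C=C(C(=O)OC)[C@H]1C=C(OS(=O)(=O)C(F)(F)F)[C@](C)(CCCO)CC1 | intermediate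
13 | tributyl(1-ethoxyvinyl)stannane | C=C(OCC)[Sn](CCCC)(CCCC)CCCC | starting material
14 | ethoxydiene, methyl 2-[(1R,4S)-3-(1-ethoxyethenyl)-4-(3-hydroxypropyl)-4-methylcyclohex-2-en-1-yl]prop-2-enoate | C=C(C(=O)OC)[C@H]1C=C(C(=C)OCC)[C@](C)(CCCO)CC1 | intermediate
15 | methyl 2-[(1R,4S)-3-acetyl-4-(3-hydroxypropyl)-4-methylcyclohex-2-en-1-yl]prop-2-enoate | C=C(C(=O)OC)[C@H]1C=C(C(C)=O)[C@](C)(CCCO)CC1 | intermediate
16 | methyl 2-[(1R,4S)-3-acetyl-4-methyl-4-(3-oxopropyl)cyclohex-2-en-1-yl]prop-2-enoate | C=C(C(=O)OC)[C@H]1C=C(C(C)=O)[C@](C)(CCC=O)CC1 | intermediate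
17 | methyl 2-[(2R,4aS,7S,8R)-7,8-dihydroxy-4a,8-dimethyl-2,3,4,4a,5,6,7,8-octahydronaphthalen-2-yl]prop-2-enoate | C=C(C(=O)OC)[C@H]1C=C2[C@](C)(CC[C@H](O)[C@]2(C)O)CC1 | intermediate
18 | angelic acid, (Z)-2-methylbut-2-enoic acid | C/C=C(/C)C(=O)O | starting material
19 | methyl 2-[(2R,4aS,7S,8R)-8-hydroxy-4a,8-dimethyl-7-{[(2Z)-2-methylbut-2-enoyl]oxy}-2,3,4,4a,5,6,7,8-octahydronaphthalen-2-yl]prop-2-enoate (methyl 3β-angeloyloxy-4β-hydroxyeudesma-5,11(13)-dien-12-oate) | C=C(C(=O)OC)[C@H]1C=C2[C@](C)(CC[C@H](OC(=O)/C(C)=C\C)[C@]2(C)O)CC1 | target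

**Step count**

Total steps: 9. Longest linear sequence: 9 steps (fully linear from 1).

**Steps most likely to fail**

Step 8. Carbon–carbon bond formation may go to the enone β-carbon C6 (6-endo ketyl addition giving a bridged ring) instead of the carbonyl carbon, the aldehyde may simply be reduced, or facial control at C4 may be incomplete. Fallback from 16: an N-heterocyclic-carbene-catalysed intramolecular crossed benzoin reaction (2-(pentafluorophenyl)-6,7-dihydro-5H-pyrrolo[2,1-c][1,2,4]triazol-2-ium tetrafluoroborate, Et3N, THF, rt) turns the aldehyde into an acyl anion equivalent that adds 1,2 to the acetyl group. Under reversible conditions this should give the α-ketol methyl 2-[(2R,4aS,8R)-8-hydroxy-4a,8-dimethyl-7-oxo-2,3,4,4a,5,6,7,8-octahydronaphthalen-2-yl]prop-2-enoate F1, with the C4 methyl equatorial. Luche reduction (NaBH4, CeCl3·7H2O, MeOH, −78 °C) with axial hydride delivery, on the face away from the axial 4-hydroxyl, should then give the cis-diol 17, where the route resumes at step 9.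

Step 1. Facial selectivity may be poor because the auxiliary must override the intrinsic preference of the ring for attack cis to the isopropenyl group, and addition to the moderately reactive acrylate may be slow. Fallback from 1, with catalyst control in place of auxiliary control:
- Me3SiCl, NaI, Et3N in MeCN gives the more substituted silyl enol ether trimethyl{[(5R)-2-methyl-5-(prop-1-en-2-yl)cyclohex-1-en-1-yl]oxy}silane F2.
- MeLi in THF, then allyl chloroformate, gives allyl (5R)-2-methyl-5-(prop-1-en-2-yl)cyclohex-1-en-1-yl carbonate F3.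
- Decarboxylative asymmetric allylic alkylation of the Tsuji–Trost type (Pd2(dba)3, (S)-t-Bu-PHOX, THF) should give (2S,5R)-2-allyl-2-methyl-5-(prop-1-en-2-yl)cyclohexan-1-one F4.
- KN(SiMe3)2 and PhNTf2 give (3R,6S)-6-allyl-6-methyl-3-(prop-1-en-2-yl)cyclohex-1-en-1-yl trifluoromethanesulfonate F5.
- Hydroboration of the monosubstituted alkene with disiamylborane, then NaBO3·4H2O, gives alcohol 8, where the route resumes at step 4.

Step 4. Hydrogen may be abstracted from the doubly allylic ring C7–H instead of the methyl group, and conversion may be low or over-oxidation may occur, as is common in selenium ene chemistry. Fallback from 8: ionic ene-type chlorination (Ca(OCl)2, solid CO2, CH2Cl2/H2O, 0 °C; chloronium ion, then proton loss from the methyl group) gives (3R,6S)-3-(3-chloroprop-1-en-2-yl)-6-(3-hydroxypropyl)-6-methylcyclohex-1-en-1-yl trifluoromethanesulfonate F6. Kornblum-type oxidation with N-methylmorpholine N-oxide and catalytic KI in MeCN then gives enal 10, where the route resumes at step 5.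

**Further compounds**

F1 | step 8 | methyl 2-[(2R,4aS,8R)-8-hydroxy-4a,8-dimethyl-7-oxo-2,3,4,4a,5,6,7,8-octahydronaphthalen-2-yl]prop-2-enoate | C=C(C(=O)OC)[C@H]1C=C2[C@](C)(CCC(=O)[C@]2(C)O)CC1
F2 | step 1 | trimethyl{[(5R)-2-methyl-5-(prop-1-en-2-yl)cyclohex-1-en-1-yl]oxy}silane | C=C(C)[C@H]1CC(O[Si](C)(C)C)=C(C)CC1
F3 | step 1 | allyl (5R)-2-methyl-5-(prop-1-en-2-yl)cyclohex-1-en-1-yl carbonate | C=C(C)[C@H]1CC(OC(=O)OCC=C)=C(C)CC1
F4 | step 1 | (2S,5R)-2-allyl-2-methyl-5-(prop-1-en-2-yl)cyclohexan-1-one | C=C(C)[C@H]1CC(=O)[C@](C)(CC=C)CC1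
F5 | step 1 | (3R,6S)-6-allyl-6-methyl-3-(prop-1-en-2-yl)cyclohex-1-en-1-yl trifluoromethanesulfonate | C=C(C)[C@H]1C=C(OS(=O)(=O)C(F)(F)F)[C@](C)(CC=C)CC1
F6 | step 4 | (3R,6S)-3-(3-chloroprop-1-en-2-yl)-6-(3-hydroxypropyl)-6-methylcyclohex-1-en-1-yl trifluoromethanesulfonate | C=C(CCl)[C@H]1C=C(OS(=O)(=O)C(F)(F)F)[C@](C)(CCCO)CC1
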